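**Plan**
1. Retrosynthetic cuts: first the C12′–C13′ bond of the macrolide (made as a C=C by ring-closing metathesis), then the benzoate C(=O)–O bond to (S)-4-bromo-4-methylpent-1-en-3-ol, then C9′–C10′ (B-alkyl Suzuki), the carbocycle bond C2′–C7′ (bromonium cyclization) and the aryl–C1′ bond (phenoxide C-geranylation).
2. Forward order: geranylated benzoate → C6′/C7′ bromohydrin → C4 chain extension → cyclohexene ring → C10′/C11′ bromohydrin carrying a vinyl group on C11′ → ester → 15-membered lactone ring last, then alkene saturation and MOM removal.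
3. Enabling feature: in the 15-membered ring (C7′ to C14′, ester O and C=O, three arene carbons, C1′, C2′) the tertiary carbinol C11′ and the acyloxy carbinol C14′ are joined by the bare C12′H2–C13′H2 unit, and each of the two can be made as a vinyl carbinol.
4. Stereochemistry: C6′/C7′ come from Sharpless epoxidation (D-(−)-DET) and C-3 bromide opening, and are passed to quaternary C7′ and to C2′ by a stereospecific chair bromonium cyclization; C10′/C11′ come from a second Sharpless epoxidation (L-(+)-DET) and bromide opening; C14′ comes from a Sharpless kinetic resolution.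

Key step: step 27

Remark: primed locants run along the terpenoid chain from the benzylic carbon C1′ to C12′ (the vinyl CH on C11′), C13′/C14′/C15′ are the vinyl CH, carbinol carbon and CMe2Br carbon of the bromo alcohol; the metathesis product is drawn E, although either alkene geometry serves because the alkene is saturated in step 28.

**Route**

Step 1
Reactants: 1 methyl 4-hydroxybenzoate; 2 geranyl bromide
Product: 4 methyl 3-[(2E)-3,7-dimethylocta-2,6-dien-1-yl]-4-hydroxybenzoate, via sodium phenoxide 3 (not isolated)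
Conditions: NaH, toluene, 0 °C → rt; then 2, rt → 50 °C
Reagents that add atoms: none
Why: ortho-C-alkylation of a sodium phenoxide held as a tight ion pair in a non-polar solvent (SN2 at the primary allylic carbon, E geometry kept), the para position being blocked by the ester.

Step 2
Reactants: 4 geranyl phenol
Product: 5 methyl 3-[(2E)-3,7-dimethylocta-2,6-dien-1-yl]-4-(pivaloyloxy)benzoate
Conditions: PivCl, Et3N, DMAP (cat.), CH2Cl2, 0 °C → rt
Reagents that add atoms: pivaloyl chloride CC(C)(C)C(=O)Cl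
Why: O-acylation makes the phenol oxygen non-nucleophilic, so that it cannot capture the C3′ cation in step 13 as an ether or acetal oxygen would.

Step 3
Reactants: 5 aryl pivalate
Product: 6 methyl 3-[(2E,6E)-8-hydroxy-3,7-dimethylocta-2,6-dien-1-yl]-4-(pivaloyloxy)benzoate
Conditions: SeO2 (0.3 equiv), t-BuOOH (3 equiv), salicylic acid (cat.), CH2Cl2, 0 °C → rt
Reagents that add atoms: selenium dioxide O=[Se]=O (oxygen carrier); tert-butyl hydroperoxide CC(C)(C)OO (terminal oxidant)
Why: SeO2/t-BuOOH allylic oxidation (ene reaction then [2,3]-shift) should pick the E-methyl of the terminal, more accessible trisubstituted alkene, as it does in geranyl and farnesyl derivatives.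

Step 4
Reactants: 6 (E)-allylic alcohol
Product: 7 methyl 3-{(2E)-5-[(2R,3R)-3-(hydroxymethyl)-3-methyloxiran-2-yl]-3-methylpent-2-en-1-yl}-4-(pivaloyloxy)benzoate
Conditions: Ti(OiPr)4 (10 mol%), D-(−)-diethyl tartrate (12 mol%), t-BuOOH (2 equiv, decane), 4 Å MS, CH2Cl2, −20 °C
Reagents that add atoms: tert-butyl hydroperoxide CC(C)(C)OO
Why: Sharpless asymmetric epoxidation, in which the D-(−)-tartrate complex delivers oxygen to the face that gives the (6′R,7′R) epoxide and the isolated C2′=C3′ alkene is not touched.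

Step 5
Reactants: 7 epoxy alcohol
Product: 8 methyl 3-[(2E,6S,7R)-6-bromo-7,8-dihydroxy-3,7-dimethyloct-2-en-1-yl]-4-(pivaloyloxy)benzoate
Conditions: Et2NH·HBr (3 equiv), Ti(OiPr)4 (1.5 equiv, promoter), CH2Cl2, 0 °C → rt
Reagents that add atoms: diethylammonium bromide CC[NH2+]CC.[Br-]
Why: titanium-chelated C-3 opening of a 2,3-epoxy alcohol, bromide attacking C6′ (the only epoxide carbon open to backside attack) with inversion to set the C6′–Br centre while C7′–O is untouched.

Step 6
Reactants: 8 bromo diol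
Product: 9 methyl 3-[(2E,6S,7R)-6-bromo-3,7-dimethyl-7,8-bis(triethylsilyloxy)oct-2-en-1-yl]-4-(pivaloyloxy)benzoate
Conditions: TESOTf (2.5 equiv), 2,6-lutidine, CH2Cl2, −78 → 0 °C
Reagents that add atoms: triethylsilyl trifluoromethanesulfonate CC[Si](CC)(CC)OS(=O)(=O)C(F)(F)F
Why: silyl triflate silylation of both hydroxyls masks the tertiary alcohol, so that the basic steps that follow cannot close the bromohydrin to an epoxide.

Step 7
Reactants: 9 bis-TES ether
Product: 10 methyl 3-[(2E,6S,7R)-6-bromo-3,7-dimethyl-8-oxo-7-(triethylsilyloxy)oct-2-en-1-yl]-4-(pivaloyloxy)benzoate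
Conditions: (COCl)2, DMSO, CH2Cl2, −78 → −40 °C; then Et3N, −78 °C → rt
Reagents that add atoms: none
Why: Swern oxidation applied directly to the silyl ether, the chlorosulfonium salt cleaving only the unhindered primary O–Si bond and oxidizing that carbon while the tertiary TES ether stays.

Step 8
Reactants: 10 α-silyloxy aldehyde
Product: 11 methyl 3-[(2E,6S,7R)-6-bromo-3,7-dimethyl-7-(triethylsilyloxy)nona-2,8-dien-1-yl]-4-(pivaloyloxy)benzoate
Conditions: Ph3PCH3Br, KHMDS, THF, 0 °C; then 10, −78 → 0 °C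
Reagents that add atoms: methyltriphenylphosphonium bromide C[P+](c1ccccc1)(c1ccccc1)c1ccccc1.[Br-]
Why: Wittig methylenation of an aldehyde that has no α-hydrogen and no free hydroxyl, so neither epimerization nor epoxide closure can compete.

Step 9
Reactants: 12 propargyl alcohol
Product: 14 (2E)-3-iodo-2-methylprop-2-en-1-ol, via alkenylalane 13 (not isolated)
Conditions: Me3Al (3 equiv), Cp2ZrCl2 (0.25 equiv), CH2Cl2, 0 °C → rt; then I2, THF, −30 → 0 °C
Reagents that add atoms: trimethylaluminium C[Al](C)C; iodine II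
Why: Negishi zirconium-catalysed carboalumination adds methyl and aluminium syn across the alkyne, and iodinolysis with retention fixes the E geometry.

Step 10
Reactants: 14 iodo alcohol
Product: 15 (2E)-3-iodo-2-methylprop-2-en-1-yl pivalate
Conditions: PivCl, pyridine, CH2Cl2, 0 °C → rt
Reagents that add atoms: pivaloyl chloride CC(C)(C)C(=O)Cl
Why: acylation gives an allylic ester that is slow to ionize with Pd(0) in step 11 and with SnCl4 in step 13.

Step 11
Reactants: 11 vinyl carbinol TES ether; 15 vinyl iodide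
Product: 17 methyl 3-[(2E,6S,7R,10E)-6-bromo-3,7,11-trimethyl-12-(pivaloyloxy)-7-(triethylsilyloxy)dodeca-2,10-dien-1-yl]-4-(pivaloyloxy)benzoate, via B-alkyl-9-BBN adduct 16 (not isolated)
Conditions: 9-BBN (1.5 equiv), THF, rt; then 15, Pd(dppf)Cl2 (5 mol%), K3PO4 (powder), DMF, 50 °C
Reagents that add atoms: none
Why: B-alkyl Suzuki–Miyaura coupling, 9-BBN hydroborating only the monosubstituted alkene at its terminus and the sp3–sp2 coupling keeping the E geometry of the iodide, with the unactivated alkyl bromide inert to Pd and the aryl pivalate safe under anhydrous base.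

Step 12
Reactants: 17 tertiary TES ether
Product: 18 methyl 3-[(2E,6S,7R,10E)-6-bromo-7-hydroxy-3,7,11-trimethyl-12-(pivaloyloxy)dodeca-2,10-dien-1-yl]-4-(pivaloyloxy)benzoate
Conditions: HF·pyridine, THF/pyridine, 0 °C → rt
Reagents that add atoms: none
Why: fluoride-driven Si–O cleavage frees the tertiary alcohol that serves as the leaving group in step 13, without touching either pivalate or the bromide.

Step 13
Reactants: 18 tertiary bromohydrin
Product: 19 methyl 3-({(1R,5S,6S)-5-bromo-2,6-dimethyl-6-[(3E)-4-methyl-5-(pivaloyloxy)pent-3-en-1-yl]cyclohex-2-en-1-yl}methyl)-4-(pivaloyloxy)benzoate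
Conditions: SnCl4 (3 equiv, promoter), CH2Cl2, −78 → −40 °C
Reagents that add atoms: none
Why: bromonium-initiated cation–olefin cyclization from an enantiopure bromohydrin, in which Lewis-acid ionization of the tertiary C7′–OH is assisted by the anti bromine and the bromonium ion is opened at C7′ by C2′ of the (E)-alkene through a chair (net retention at C7′, arylmethyl equatorial at C2′, hence Br, CH3 and CH2Ar cis), after which the C3′ cation should lose the C4′ proton.

Step 14
Reactants: 19 bis-pivalate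
Product: 20 methyl 3-({(1R,5S,6S)-5-bromo-6-[(3E)-5-hydroxy-4-methylpent-3-en-1-yl]-2,6-dimethylcyclohex-2-en-1-yl}methyl)-4-hydroxybenzoate
Conditions: NaOMe (4 equiv), MeOH, rt → 40 °C
Reagents that add atoms: none
Why: methoxide transesterification removes the aryl and the allylic pivalate, leaves the methyl benzoate unchanged (degenerate exchange) and spares the equatorial neopentyl bromide, which resists both SN2 and E2.

Step 15
Reactants: 20 phenol allylic alcohol
Product: 21 methyl 3-({(1R,5S,6S)-5-bromo-6-[(3E)-5-hydroxy-4-methylpent-3-en-1-yl]-2,6-dimethylcyclohex-2-en-1-yl}methyl)-4-(methoxymethoxy)benzoate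
Conditions: MOMCl (1.2 equiv), K2CO3, acetone, 0 °C → rt
Reagents that add atoms: chloromethyl methyl ether COCCl
Why: Williamson-type alkylation of the phenoxide only, since carbonate deprotonates the acidic para-ester phenol but not the allylic alcohol.

Step 16
Reactants: 21 (E)-allylic alcohol
Product: 22 methyl 3-({(1R,5S,6S)-5-bromo-6-{2-[(2S,3S)-3-(hydroxymethyl)-3-methyloxiran-2-yl]ethyl}-2,6-dimethylcyclohex-2-en-1-yl}methyl)-4-(methoxymethoxy)benzoate
Conditions: Ti(OiPr)4 (10 mol%), L-(+)-diethyl tartrate (12 mol%), t-BuOOH (2 equiv, decane), 4 Å MS, CH2Cl2, −20 °C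
Reagents that add atoms: tert-butyl hydroperoxide CC(C)(C)OO
Why: Sharpless asymmetric epoxidation under reagent control, L-(+)-tartrate giving the (10′S,11′S) epoxide, with the trisubstituted ring alkene (not an allylic alcohol) left alone.

Step 17
Reactants: 22 epoxy alcohol
Product: 23 methyl 3-({(1R,5S,6S)-5-bromo-6-[(3R,4S)-3-bromo-4,5-dihydroxy-4-methylpentyl]-2,6-dimethylcyclohex-2-en-1-yl}methyl)-4-(methoxymethoxy)benzoate
Conditions: Et2NH·HBr (3 equiv), Ti(OiPr)4 (1.5 equiv, promoter), CH2Cl2, 0 °C → rt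
Reagents that add atoms: diethylammonium bromide CC[NH2+]CC.[Br-]
Why: the same titanium-chelated C-3 epoxy alcohol opening, bromide inverting C10′ (to R) while the C11′–O bond and configuration are kept.

Step 18
Reactants: 23 bromo diol
Product: 24 methyl 3-({(1R,5S,6S)-5-bromo-6-[(3R,4S)-3-bromo-4-methyl-4,5-bis(triethylsilyloxy)pentyl]-2,6-dimethylcyclohex-2-en-1-yl}methyl)-4-(methoxymethoxy)benzoate
Conditions: TESOTf (2.5 equiv), 2,6-lutidine, CH2Cl2, −78 → −40 °C
Reagents that add atoms: triethylsilyl trifluoromethanesulfonate CC[Si](CC)(CC)OS(=O)(=O)C(F)(F)F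
Why: low-temperature silyl triflate silylation of both hydroxyls, run cold so that the aryl MOM acetal is not attacked by the silyl triflate.

Step 19
Reactants: 24 bis-TES ether
Product: 25 methyl 3-({(1R,5S,6S)-5-bromo-6-[(3R,4S)-3-bromo-4-methyl-5-oxo-4-(triethylsilyloxy)pentyl]-2,6-dimethylcyclohex-2-en-1-yl}methyl)-4-(methoxymethoxy)benzoate
Conditions: (COCl)2, DMSO, CH2Cl2, −78 → −40 °C; then Et3N, −78 °C → rt
Reagents that add atoms: none
Why: Swern oxidation of the primary TES ether in the presence of the tertiary one, as in step 7.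

Step 20
Reactants: 25 α-silyloxy aldehyde
Product: 26 methyl 3-({(1R,5S,6S)-5-bromo-6-[(3R,4S)-3-bromo-4-methyl-4-(triethylsilyloxy)hex-5-en-1-yl]-2,6-dimethylcyclohex-2-en-1-yl}methyl)-4-(methoxymethoxy)benzoate
Conditions: Ph3PCH3Br, KHMDS, THF, 0 °C; then 25, −78 → 0 °C
Reagents that add atoms: methyltriphenylphosphonium bromide C[P+](c1ccccc1)(c1ccccc1)c1ccccc1.[Br-]
Why: Wittig methylenation installs the first metathesis alkene on C11′, the aldehyde being far more electrophilic than the electron-rich methyl benzoate.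

Step 21
Reactants: 26 methyl ester
Product: 27 3-({(1R,5S,6S)-5-bromo-6-[(3R,4S)-3-bromo-4-methyl-4-(triethylsilyloxy)hex-5-en-1-yl]-2,6-dimethylcyclohex-2-en-1-yl}methyl)-4-(methoxymethoxy)benzoic acid
Conditions: LiOH·H2O, THF/MeOH/H2O, rt; then 0.5 M HCl, 0 °C, to pH 4
Reagents that add atoms: lithium hydroxide [Li+].[OH-]
Why: saponification (acyl–oxygen cleavage) is safe here because the tertiary alcohol is silylated, so no bromohydrin alkoxide can form, and both secondary bromides sit next to fully substituted carbons and are slow toward hydroxide.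

Step 22
Reactants: 28 isobutyraldehyde
Product: 29 2-bromo-2-methylpropanal
Conditions: Br2 (1.0 equiv), CH2Cl2, 0 °C
Reagents that add atoms: bromine BrBr
Why: acid-autocatalysed α-bromination through the enol, which can only give the monobromide because there is a single α-hydrogen.

Step 23
Reactants: 29 2-bromo-2-methylpropanal; 30 vinylmagnesium bromide
Product: 31 rac-4-bromo-4-methylpent-1-en-3-ol
Conditions: THF, −78 °C; aqueous NH4Cl quench at −78 °C
Reagents that add atoms: none
Why: Grignard 1,2-addition to a highly electrophilic α-bromo aldehyde, quenched cold so that the magnesium alkoxide does not close to the epoxide.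

Step 24
Reactants: 31 racemic bromo alcohol
Product: 32 (3S)-4-bromo-4-methylpent-1-en-3-ol
Conditions: Ti(OiPr)4 (1.0 equiv, promoter), L-(+)-diisopropyl tartrate (1.2 equiv), t-BuOOH (0.6 equiv), 4 Å MS, CH2Cl2, −20 °C, taken past half conversion
Reagents that add atoms: none
Why: Sharpless kinetic resolution of a secondary allylic alcohol, L-(+)-tartrate epoxidizing the (R)-enantiomer (the spatial counterpart of the usual fast-reacting isomer) and leaving the (S)-alcohol enantioenriched.

Step 25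
Reactants: 27 acid; 32 (S)-bromo alcohol
Product: 34 (3S)-4-bromo-4-methylpent-1-en-3-yl 3-({(1R,5S,6S)-5-bromo-6-[(3R,4S)-3-bromo-4-methyl-4-(triethylsilyloxy)hex-5-en-1-yl]-2,6-dimethylcyclohex-2-en-1-yl}methyl)-4-(methoxymethoxy)benzoate, via mixed anhydride 33 (not isolated)
Conditions: 2,4,6-trichlorobenzoyl chloride, Et3N, toluene, rt; then 32, DMAP, toluene, rt
Reagents that add atoms: none
Why: Yamaguchi esterification acylates the hindered secondary alcohol through the acyl-DMAP species without forming an alkoxide, so the carbinol configuration is kept and the tertiary bromide is not displaced.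

Step 26
Reactants: 34 ester with tertiary TES ether
Product: 35 (3S)-4-bromo-4-methylpent-1-en-3-yl 3-({(1R,5S,6S)-5-bromo-6-[(3R,4S)-3-bromo-4-hydroxy-4-methylhex-5-en-1-yl]-2,6-dimethylcyclohex-2-en-1-yl}methyl)-4-(methoxymethoxy)benzoate
Conditions: HF·pyridine, THF/pyridine, 0 °C → rt
Reagents that add atoms: none
Why: fluoride desilylation under weakly acidic conditions frees the tertiary allylic alcohol for the metathesis without touching the MOM acetal, the ester or the bromides.

Step 27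
Reactants: 35 diene ester
Product: 36 unsaturated 15-membered macrolide MOM ether (12′E; 2′R,6′S,7′S,10′R,11′S,14′S)
Conditions: Hoveyda–Grubbs II (15 mol%, in portions), toluene (1 mM), 80 °C, Ar sparge
Reagents that add atoms: none
Why: The ruthenium alkylidene should load on the vinyl group at C11′, helped by the free tertiary allylic hydroxyl, and close onto the vinyl group of the allylic benzoate through metallacyclobutane formation and cycloreversion, with loss of ethene. The closest known reaction type is ring-closing metathesis macrocyclization of dienes that end in an allylic alcohol and an allylic ester. The one ring formed is the 15-membered lactone, closed by joining the two internal alkene carbons C12′ and C13′, so both new sp2 carbons lie in the ring. No stereocentre is created, since C11′ and C14′ on either side of the new bond are already fixed and either alkene geometry is acceptable. The step needs ring closure to beat dimerization, which high dilution, portionwise catalyst addition and ethene removal should secure. It also needs the two monosubstituted alkenes to react and not the ring alkene, which is trisubstituted and hindered and therefore not a competent partner.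

Step 28
Reactants: 36 unsaturated macrolide
Product: 37 saturated macrolide MOM ether (2′R,6′S,7′S,10′R,11′S,14′S)
Conditions: KO2CN=NCO2K (excess), AcOH (slow addition), MeOH/CH2Cl2, rt
Reagents that add atoms: none
Why: diimide syn-transfer hydrogenation prefers the disubstituted alkene over the trisubstituted ring alkene, cannot cleave C–Br bonds, and is generated under acidic conditions that do not close the bromohydrin.

Step 29
Reactants: 37 MOM ether
Product: 38 target CNP0215732.1
Conditions: HCl (0.5 M in MeOH), CH2Cl2, 0 °C → rt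
Reagents that add atoms: none
Why: acid-catalysed acetal exchange of the aryl MOM ether with methanol, mild enough to leave the tertiary alcohol, the three bromides, the lactone and the ring alkene unchanged.

**Compound list**
1 | methyl 4-hydroxybenzoate | COC(=O)c1ccc(O)cc1 | starting material
2 | geranyl bromide, (2E)-1-bromo-3,7-dimethylocta-2,6-diene | CC(C)=CCC/C(C)=C/CBr | starting material
3 | sodium 4-(methoxycarbonyl)phenolate | COC(=O)c1ccc([O-])cc1.[Na+] | intermediate (not isolated)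
4 | methyl 3-[(2E)-3,7-dimethylocta-2,6-dien-1-yl]-4-hydroxybenzoate | COC(=O)c1ccc(O)c(C/C=C(\C)CCC=C(C)C)c1 | intermediate
5 | methyl 3-[(2E)-3,7-dimethylocta-2,6-dien-1-yl]-4-(pivaloyloxy)benzoate | COC(=O)c1ccc(OC(=O)C(C)(C)C)c(C/C=C(\C)CCC=C(C)C)c1 | intermediate
6 | methyl 3-[(2E,6E)-8-hydroxy-3,7-dimethylocta-2,6-dien-1-yl]-4-(pivaloyloxy)benzoate | COC(=O)c1ccc(OC(=O)C(C)(C)C)c(C/C=C(\C)CC/C=C(\C)CO)c1 | intermediate
7 | methyl 3-{(2E)-5-[(2R,3R)-3-(hydroxymethyl)-3-methyloxiran-2-yl]-3-methylpent-2-en-1-yl}-4-(pivaloyloxy)benzoate | COC(=O)c1ccc(OC(=O)C(C)(C)C)c(C/C=C(\C)CC[C@H]2O[C@]2(C)CO)c1 | intermediate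
8 | methyl 3-[(2E,6S,7R)-6-bromo-7,8-dihydroxy-3,7-dimethyloct-2-en-1-yl]-4-(pivaloyloxy)benzoate | COC(=O)c1ccc(OC(=O)C(C)(C)C)c(C/C=C(\C)CC[C@H](Br)[C@](C)(O)CO)c1 | intermediate
9 | methyl 3-[(2E,6S,7R)-6-bromo-3,7-dimethyl-7,8-bis(triethylsilyloxy)oct-2-en-1-yl]-4-(pivaloyloxy)benzoate | COC(=O)c1ccc(OC(=O)C(C)(C)C)c(C/C=C(\C)CC[C@H](Br)[C@](C)(O[Si](CC)(CC)CC)CO[Si](CC)(CC)CC)c1 | intermediate
10 | methyl 3-[(2E,6S,7R)-6-bromo-3,7-dimethyl-8-oxo-7-(triethylsilyloxy)oct-2-en-1-yl]-4-(pivaloyloxy)benzoate | COC(=O)c1ccc(OC(=O)C(C)(C)C)c(C/C=C(\C)CC[C@H](Br)[C@](C)(O[Si](CC)(CC)CC)C=O)c1 | intermediate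
11 | methyl 3-[(2E,6S,7R)-6-bromo-3,7-dimethyl-7-(triethylsilyloxy)nona-2,8-dien-1-yl]-4-(pivaloyloxy)benzoate | COC(=O)c1ccc(OC(=O)C(C)(C)C)c(C/C=C(\C)CC[C@H](Br)[C@](C)(O[Si](CC)(CC)CC)C=C)c1 | intermediate
12 | propargyl alcohol (prop-2-yn-1-ol) | C#CCO | starting material
13 | dimethylaluminium (2E)-3-(dimethylalumanyl)-2-methylprop-2-en-1-olate | C[Al](C)/C=C(\C)CO[Al](C)C | intermediate (not isolated)
14 | (2E)-3-iodo-2-methylprop-2-en-1-ol | OC/C(C)=C/I | intermediate
15 | (2E)-3-iodo-2-methylprop-2-en-1-yl pivalate | CC(C)(C)C(=O)OC/C(C)=C/I | intermediate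
16 | B-alkyl-9-BBN adduct of 11 (boron on C9′; 6′S,7′R) | COC(=O)c1ccc(OC(=O)C(C)(C)C)c(C/C=C(\C)CC[C@H](Br)[C@](C)(O[Si](CC)(CC)CC)CCB2C3CCCC2CCC3)c1 | intermediate (not isolated)
17 | methyl 3-[(2E,6S,7R,10E)-6-bromo-3,7,11-trimethyl-12-(pivaloyloxy)-7-(triethylsilyloxy)dodeca-2,10-dien-1-yl]-4-(pivaloyloxy)benzoate | COC(=O)c1ccc(OC(=O)C(C)(C)C)c(C/C=C(\C)CC[C@H](Br)[C@](C)(O[Si](CC)(CC)CC)CC/C=C(\C)COC(=O)C(C)(C)C)c1 | intermediate
18 | methyl 3-[(2E,6S,7R,10E)-6-bromo-7-hydroxy-3,7,11-trimethyl-12-(pivaloyloxy)dodeca-2,10-dien-1-yl]-4-(pivaloyloxy)benzoate | COC(=O)c1ccc(OC(=O)C(C)(C)C)c(C/C=C(\C)CC[C@H](Br)[C@](C)(O)CC/C=C(\C)COC(=O)C(C)(C)C)c1 | intermediate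
19 | methyl 3-({(1R,5S,6S)-5-bromo-2,6-dimethyl-6-[(3E)-4-methyl-5-(pivaloyloxy)pent-3-en-1-yl]cyclohex-2-en-1-yl}methyl)-4-(pivaloyloxy)benzoate | CC1=CC[C@H](Br)[C@@](C)(CC/C=C(\C)COC(=O)C(C)(C)C)[C@@H]1Cc1cc(ccc1OC(=O)C(C)(C)C)C(=O)OC | intermediate
20 | methyl 3-({(1R,5S,6S)-5-bromo-6-[(3E)-5-hydroxy-4-methylpent-3-en-1-yl]-2,6-dimethylcyclohex-2-en-1-yl}methyl)-4-hydroxybenzoate | CC1=CC[C@H](Br)[C@@](C)(CC/C=C(\C)CO)[C@@H]1Cc1cc(ccc1O)C(=O)OC | intermediate
21 | methyl 3-({(1R,5S,6S)-5-bromo-6-[(3E)-5-hydroxy-4-methylpent-3-en-1-yl]-2,6-dimethylcyclohex-2-en-1-yl}methyl)-4-(methoxymethoxy)benzoate | CC1=CC[C@H](Br)[C@@](C)(CC/C=C(\C)CO)[C@@H]1Cc1cc(ccc1OCOC)C(=O)OC | intermediate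
22 | methyl 3-({(1R,5S,6S)-5-bromo-6-{2-[(2S,3S)-3-(hydroxymethyl)-3-methyloxiran-2-yl]ethyl}-2,6-dimethylcyclohex-2-en-1-yl}methyl)-4-(methoxymethoxy)benzoate | CC1=CC[C@H](Br)[C@@](C)(CC[C@@H]2O[C@@]2(C)CO)[C@@H]1Cc1cc(ccc1OCOC)C(=O)OC | intermediate
23 | methyl 3-({(1R,5S,6S)-5-bromo-6-[(3R,4S)-3-bromo-4,5-dihydroxy-4-methylpentyl]-2,6-dimethylcyclohex-2-en-1-yl}methyl)-4-(methoxymethoxy)benzoate | CC1=CC[C@H](Br)[C@@](C)(CC[C@@H](Br)[C@@](C)(O)CO)[C@@H]1Cc1cc(ccc1OCOC)C(=O)OC | intermediate
24 | methyl 3-({(1R,5S,6S)-5-bromo-6-[(3R,4S)-3-bromo-4-methyl-4,5-bis(triethylsilyloxy)pentyl]-2,6-dimethylcyclohex-2-en-1-yl}methyl)-4-(methoxymethoxy)benzoate | CC1=CC[C@H](Br)[C@@](C)(CC[C@@H](Br)[C@@](C)(O[Si](CC)(CC)CC)CO[Si](CC)(CC)CC)[C@@H]1Cc1cc(ccc1OCOC)C(=O)OC | intermediate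
25 | methyl 3-({(1R,5S,6S)-5-bromo-6-[(3R,4S)-3-bromo-4-methyl-5-oxo-4-(triethylsilyloxy)pentyl]-2,6-dimethylcyclohex-2-en-1-yl}methyl)-4-(methoxymethoxy)benzoate | CC1=CC[C@H](Br)[C@@](C)(CC[C@@H](Br)[C@@](C)(O[Si](CC)(CC)CC)C=O)[C@@H]1Cc1cc(ccc1OCOC)C(=O)OC | intermediate
26 | methyl 3-({(1R,5S,6S)-5-bromo-6-[(3R,4S)-3-bromo-4-methyl-4-(triethylsilyloxy)hex-5-en-1-yl]-2,6-dimethylcyclohex-2-en-1-yl}methyl)-4-(methoxymethoxy)benzoate | CC1=CC[C@H](Br)[C@@](C)(CC[C@@H](Br)[C@@](C)(O[Si](CC)(CC)CC)C=C)[C@@H]1Cc1cc(ccc1OCOC)C(=O)OC | intermediate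
27 | 3-({(1R,5S,6S)-5-bromo-6-[(3R,4S)-3-bromo-4-methyl-4-(triethylsilyloxy)hex-5-en-1-yl]-2,6-dimethylcyclohex-2-en-1-yl}methyl)-4-(methoxymethoxy)benzoic acid | CC1=CC[C@H](Br)[C@@](C)(CC[C@@H](Br)[C@@](C)(O[Si](CC)(CC)CC)C=C)[C@@H]1Cc1cc(ccc1OCOC)C(=O)O | intermediate
28 | isobutyraldehyde | CC(C)C=O | starting material
29 | 2-bromo-2-methylpropanal | CC(C)(Br)C=O | intermediate
30 | vinylmagnesium bromide | C=C[Mg]Br | starting material
31 | rac-4-bromo-4-methylpent-1-en-3-ol | C=CC(O)C(C)(C)Br | intermediate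
32 | (3S)-4-bromo-4-methylpent-1-en-3-ol | C=C[C@H](O)C(C)(C)Br | intermediate
33 | mixed anhydride of acid 27 with 2,4,6-trichlorobenzoic acid | CC1=CC[C@H](Br)[C@@](C)(CC[C@@H](Br)[C@@](C)(O[Si](CC)(CC)CC)C=C)[C@@H]1Cc1cc(ccc1OCOC)C(=O)OC(=O)c1c(Cl)cc(Cl)cc1Cl | intermediate (not isolated)
34 | (3S)-4-bromo-4-methylpent-1-en-3-yl 3-({(1R,5S,6S)-5-bromo-6-[(3R,4S)-3-bromo-4-methyl-4-(triethylsilyloxy)hex-5-en-1-yl]-2,6-dimethylcyclohex-2-en-1-yl}methyl)-4-(methoxymethoxy)benzoate | CC1=CC[C@H](Br)[C@@](C)(CC[C@@H](Br)[C@@](C)(O[Si](CC)(CC)CC)C=C)[C@@H]1Cc1cc(ccc1OCOC)C(=O)O[C@@H](C=C)C(C)(C)Br | intermediate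
35 | (3S)-4-bromo-4-methylpent-1-en-3-yl 3-({(1R,5S,6S)-5-bromo-6-[(3R,4S)-3-bromo-4-hydroxy-4-methylhex-5-en-1-yl]-2,6-dimethylcyclohex-2-en-1-yl}methyl)-4-(methoxymethoxy)benzoate | CC1=CC[C@H](Br)[C@@](C)(CC[C@@H](Br)[C@@](C)(O)C=C)[C@@H]1Cc1cc(ccc1OCOC)C(=O)O[C@@H](C=C)C(C)(C)Br | intermediate
36 | unsaturated 15-membered macrolide MOM ether (12′E; 2′R,6′S,7′S,10′R,11′S,14′S) | CC1=CC[C@H](Br)[C@@]2(C)CC[C@@H](Br)[C@@](C)(O)/C=C/[C@@H](C(C)(C)Br)OC(=O)c3ccc(OCOC)c(c3)C[C@H]12 | intermediate
37 | saturated macrolide MOM ether (2′R,6′S,7′S,10′R,11′S,14′S) | CC1=CC[C@H](Br)[C@@]2(C)CC[C@@H](Br)[C@@](C)(O)CC[C@@H](C(C)(C)Br)OC(=O)c3ccc(OCOC)c(c3)C[C@H]12 | intermediate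
38 | CNP0215732.1 (free phenol macrolide; 2′R,6′S,7′S,10′R,11′S,14′S) | CC1=CC[C@H](Br)[C@@]2(C)CC[C@@H](Br)[C@@](C)(O)CC[C@@H](C(C)(C)Br)OC(=O)c3ccc(O)c(c3)C[C@H]12 | target

**Step count and risks**
Total step count: 29. Longest linear sequence: 24 steps (steps 1–8, 11–21, 25–29).

Most likely to fail, in this order:

1. Step 13 (cationic ring closure). The tertiary cation may be diverted before or after the ring forms: the Lewis acid can be tied up by, or can ionize, the allylic pivalate of the long chain, the second trisubstituted alkene can engage the cation, and the C3′ cation can lose the wrong proton or pick up chloride. The fallback closes the ring on a simpler substrate and attaches the chain afterwards. It sets out from bromo diol 8. Silylation of the primary hydroxyl (TBDPSCl, imidazole, CH2Cl2) should give the mono-TBDPS ether F1, which carries a single alkene and no allylic ester. The same SnCl4 ionization and chair cyclization should give the bromocyclohexene silyl ether F2. The silyloxymethyl group slows ionization, which is why this order is held in reserve. Buffered TBAF/AcOH then gives the neopentyl alcohol F3, Dess–Martin oxidation the aldehyde F4 and Wittig methylenation the vinyl compound F5. Hydroboration with 9-BBN gives the B-alkyl-9-BBN adduct F6 (not isolated), and Suzuki coupling with iodide 15 (Pd(dppf)Cl2, K3PO4, DMF) comes back to the route at 19.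

2. Step 27 (ring-closing metathesis). Because both vinyl groups are hindered, catalyst loading may be slow enough that intermolecular metathesis and catalyst decay outrun ring closure. The fallback keeps the same bond and ring closure but delivers the carbene by relay. It sets out from aldehyde 25. A Wittig reaction with the ylide of (hex-5-en-1-yl)triphenylphosphonium bromide (KHMDS, THF, −78 °C) should give the relay diene F7, mainly as the Z alkene. Saponification as in step 21 gives the acid F8, Yamaguchi esterification with 32 the ester F9, and HF·pyridine the relay precursor F10. With Hoveyda–Grubbs II (toluene, 1 mM, 60 °C) the catalyst loads on the unhindered terminal alkene, expels cyclopentene to place the carbene on C12′, and closes onto the ester-side vinyl group. This comes back to the route at 36.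

3. Step 28 (alkene saturation). Hydrogen transfer may stall, because diimide disproportionates faster than it reduces an alkene shielded by a quaternary carbinol on one side and a branched acyloxy carbon on the other. The fallback sets out from 36 and replaces transfer reduction by hydroxyl-directed homogeneous hydrogenation ([Rh(nbd)(dppb)]BF4, H2, 50 bar, CH2Cl2, rt). The tertiary allylic alcohol binds the cationic rhodium and directs it to the adjacent disubstituted alkene, while the undirected trisubstituted ring alkene and the alkyl bromides should not react. This comes back to the route at 37 without any new compound.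

Further compounds
F1 | step 13 | methyl 3-[(2E,6S,7R)-6-bromo-8-(tert-butyldiphenylsilyloxy)-7-hydroxy-3,7-dimethyloct-2-en-1-yl]-4-(pivaloyloxy)benzoate | COC(=O)c1ccc(OC(=O)C(C)(C)C)c(C/C=C(\C)CC[C@H](Br)[C@](C)(O)CO[Si](c2ccccc2)(c2ccccc2)C(C)(C)C)c1
F2 | step 13 | methyl 3-({(1R,5S,6R)-5-bromo-6-[(tert-butyldiphenylsilyloxy)methyl]-2,6-dimethylcyclohex-2-en-1-yl}methyl)-4-(pivaloyloxy)benzoate | CC1=CC[C@H](Br)[C@@](C)(CO[Si](c2ccccc2)(c2ccccc2)C(C)(C)C)[C@@H]1Cc1cc(ccc1OC(=O)C(C)(C)C)C(=O)OC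
F3 | step 13 | methyl 3-{[(1R,5S,6R)-5-bromo-6-(hydroxymethyl)-2,6-dimethylcyclohex-2-en-1-yl]methyl}-4-(pivaloyloxy)benzoate | CC1=CC[C@H](Br)[C@@](C)(CO)[C@@H]1Cc1cc(ccc1OC(=O)C(C)(C)C)C(=O)OC
F4 | step 13 | methyl 3-{[(1R,5S,6R)-5-bromo-6-formyl-2,6-dimethylcyclohex-2-en-1-yl]methyl}-4-(pivaloyloxy)benzoate | CC1=CC[C@H](Br)[C@@](C)(C=O)[C@@H]1Cc1cc(ccc1OC(=O)C(C)(C)C)C(=O)OC
F5 | step 13 | methyl 3-{[(1R,5S,6S)-5-bromo-6-ethenyl-2,6-dimethylcyclohex-2-en-1-yl]methyl}-4-(pivaloyloxy)benzoate | CC1=CC[C@H](Br)[C@@](C)(C=C)[C@@H]1Cc1cc(ccc1OC(=O)C(C)(C)C)C(=O)OC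
F6 | step 13 | B-alkyl-9-BBN adduct of F5 (boron on the terminal carbon of the former vinyl group; not isolated) | CC1=CC[C@H](Br)[C@@](C)(CCB2C3CCCC2CCC3)[C@@H]1Cc1cc(ccc1OC(=O)C(C)(C)C)C(=O)OC
F7 | step 27 | methyl 3-({(1R,5S,6S)-5-bromo-6-[(3R,4S,5Z)-3-bromo-4-methyl-4-(triethylsilyloxy)undeca-5,10-dien-1-yl]-2,6-dimethylcyclohex-2-en-1-yl}methyl)-4-(methoxymethoxy)benzoate | CC1=CC[C@H](Br)[C@@](C)(CC[C@@H](Br)[C@@](C)(O[Si](CC)(CC)CC)/C=C\CCCC=C)[C@@H]1Cc1cc(ccc1OCOC)C(=O)OC
F8 | step 27 | benzoic acid corresponding to F7 | CC1=CC[C@H](Br)[C@@](C)(CC[C@@H](Br)[C@@](C)(O[Si](CC)(CC)CC)/C=C\CCCC=C)[C@@H]1Cc1cc(ccc1OCOC)C(=O)O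
F9 | step 27 | (3S)-4-bromo-4-methylpent-1-en-3-yl ester of F8 (tertiary TES ether) | CC1=CC[C@H](Br)[C@@](C)(CC[C@@H](Br)[C@@](C)(O[Si](CC)(CC)CC)/C=C\CCCC=C)[C@@H]1Cc1cc(ccc1OCOC)C(=O)O[C@@H](C=C)C(C)(C)Br
F10 | step 27 | relay precursor: F9 with the free tertiary alcohol at C11′ | CC1=CC[C@H](Br)[C@@](C)(CC[C@@H](Br)[C@@](C)(O)/C=C\CCCC=C)[C@@H]1Cc1cc(ccc1OCOC)C(=O)O[C@@H](C=C)C(C)(C)Br
F0 | step 28 | none | none
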